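(Readings and results stem from a simulated flask on assumed constants; the scatter is artificial.)

Free monomer plus monomer in chains should stay near the charge. Wednesday's last reading sums to 100% and Tuesday's to 96.0%. After 8.00 d those runs still hold 80% and 73% as free monomer, so you can roughly freeze free monomer at its charge.

| flask | free monomer | transfer agent | pre-initiator | remark | time |
|---|---|---|---|---|---|
| Wednesday's | 0.029 M | 0.56 mM | 1 mol% | run made earlier |  |
| Tuesday's | 0.083 M | 0.56 mM | 1 mol% | run made earlier |  |
| south | 0.056 M | 0.560 mM | 1 mol% |  | 10 d |
| west | 0.020 M | 0.560 mM | 1 mol% |  | 10 d |

| run | time / d | monomer in chains / % | free monomer / % |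
|---|---|---|---|
| Wednesday's | 0.625 | 0 | 97 |
| Wednesday's | 1.04 | 2 | 98 |
| Wednesday's | 2.08 | 4 | 93 |
| Wednesday's | 4.00 | 13 | 90 |
| Wednesday's | 8.00 | 20 | 80 |
| Tuesday's | 0.625 | 1 | 98 |
| Tuesday's | 1.04 | 9 | 98 |
| Tuesday's | 2.08 | 9 | 92 |
| Tuesday's | 4.00 | 13 | 84 |
| Tuesday's | 8.00 | 23 | 73 |

(standard deviation of a reading: 1.5 percentage points)

- the average divides the monomer in chains by the number of chains begun, living and dead together
- what was read earlier has a scatter of 1.5 percentage points, one standard deviation
- the earlier runs do not show the number of chains; that part of a forecast is a guess

* which of the two ends with the longer chains by the average number of monomer units in a chain (chains begun, living or dead) ("neither" if they lie within 10%) (south / west / neither)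
* average number of monomer units in a chain (chains begun, living or dead) at the end, south
* average number of monomer units in a chain (chains begun, living or dead) at the end, west

South and west look nearly the same: they share their transfer agent, their loading of pre-initiator and their time. They differ in the free monomer charged. The readings show no chain count, so you need a ratio instead.

Call the charged transfer agent, as a fraction of the charged free monomer, x. It is 1.00% in south and 2.80% in west. This x, the transfer ratio, sets the two partners of a growing chain against each other: transfer agent and free monomer.

Suppose each added unit carries a chance a of stopping the chain, plus a chance b × x from transfer agent. Then: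

reciprocal length = a + b × x

With a zero, south's chains are longer by a factor of 2.80. With a positive, the factor is smaller. On this supposition, with b positive, my reckoning says south, by no more than that factor.

The forecast says south, with 24 (13 to 38) for south and 7.5 (5 to 12) for west. Its stated caution: “The number of chains is the guess.” Its factor of 3.20 is larger than my limit.

The flask gives south: 36.3 against 26.7, a factor of 1.36.

    free monomer + living end → monomer in chains + living end, rate k1*[living end]*[free monomer] (k = 0.0220 M⁻¹ s⁻¹)
    living end + transfer agent → dead chain (kL = 0.0110 M⁻¹ s⁻¹)
    free monomer + initiator → living end + monomer in chains (k = 0.00620 M⁻¹ s⁻¹)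
    living end + free monomer → dead end (k = 4.90 × 10⁻⁴ M⁻¹ s⁻¹)
    pre-initiator → initiator (k = 1.50 × 10⁻⁶ s⁻¹)

West charged with south's free monomer has south's x and ends at 36.3, not 26.7, so the free monomer charge is the main reason for the gap. The two flasks put b, the chain-transfer constant of the Mayo equation, at 0.551, and a at 0.0221. The neighbour charged with 0.22 M has x = 0.255%, which gives a length of 42.5, and it ends at 42.9.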